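**Retrosynthetic overview** (locants are germacrane locants of the target: ring C1–C10, lactone carbons C11–C13, C14 on C10, C15 on C4)
1. Target 33 comes from α-phosphono lactone 27 by C8 acylation, Horner–Wadsworth–Emmons methylenation, exchange of the C9 silyl ether for acetate and desilylation.
2. Key disconnection C7–C11: the strategy rests on the trans-fused γ-lactone ring O6–C12–C11–C7–C6 and the C6–C7–C8 array (O6 and O8 on one face, C11 on the other). It is opened to the ten-membered 7,8-cis-epoxide 24, whose epoxide oxygen is syn to O6 and whose O6 carries a diethylphosphonoacetate.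
3. Ten-membered ring: ring-closing metathesis at C1=C10 of acyclic diene 20. C9 comes from Felkin–Anh addition of a 2-lithioallyl ether to cis-epoxy aldehyde 15, and the epoxide from Sharpless epoxidation of Z-allylic alcohol 13.
4. C6 comes from asymmetric alkynylation of enal 7. Its ring-cis C4=C5 alkene is made from but-2-yne-1,4-diol by trans-hydroalumination/iodination and Negishi coupling.
5. Ring order: ten-membered carbocycle first (step 13), γ-lactone second (step 16).

Key step: step 16

Assumption: the (S,S)-ProPhenol/Me2Zn catalyst is taken to add the alkynyl group to the enal face that gives the (6R)-carbinol 10; if the sense is the opposite, the (R,R)-ligand is used and nothing else changes.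

Step 1
Reactants: 1 but-2-yne-1,4-diol
Product: 2 4-[(tert-butyldiphenylsilyl)oxy]but-2-yn-1-ol
Conditions: NaH (1.0 equiv), THF, 0 °C to rt; then TBDPSCl
Reagents that add atoms: tert-butyl(chloro)diphenylsilane, CC(C)(C)[Si](Cl)(c1ccccc1)c1ccccc1
Why: Monosilylation of a symmetrical diol through its monosodium alkoxide (Williamson-type O-silylation) should leave the second hydroxyl free for the directed reduction.

Step 2
Reactants: 2 4-[(tert-butyldiphenylsilyl)oxy]but-2-yn-1-ol
Product: 4 (2Z)-4-[(tert-butyldiphenylsilyl)oxy]-3-iodobut-2-en-1-ol, via cyclic vinylalanate 3 (not isolated)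
Conditions: NaAlH2(OCH2CH2OMe)2 (Red-Al), THF, 0 °C; then I2, THF, −78 to 0 °C
Reagents that add atoms: iodine, II
Why: Hydroxyl-directed trans-hydroalumination of the propargylic alcohol places aluminium on the future C4 inside a five-membered alkoxyalanate, and iododealumination with retention gives the vinyl iodide with iodine cis to CH2OH, which fixes the ring-cis C4=C5 geometry.

Step 3
Reactants: 4 (2Z)-4-[(tert-butyldiphenylsilyl)oxy]-3-iodobut-2-en-1-ol; 5 but-3-en-1-ylzinc bromide
Product: 6 (2E)-3-{[(tert-butyldiphenylsilyl)oxy]methyl}hepta-2,6-dien-1-ol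
Conditions: 5 (2.5 equiv), PdCl2(dppf) (5 mol%), THF, rt to 50 °C
Reagents that add atoms: none
Why: Negishi sp2–sp3 cross-coupling proceeds with retention of alkene geometry, so the butenyl chain (C3–C1) ends cis to C6; the bidentate phosphine suppresses β-hydride elimination and the free hydroxyl is carried as its zinc alkoxide.

Step 4
Reactants: 6 (2E)-3-{[(tert-butyldiphenylsilyl)oxy]methyl}hepta-2,6-dien-1-ol
Product: 7 (2E)-3-{[(tert-butyldiphenylsilyl)oxy]methyl}hepta-2,6-dienal
Conditions: MnO2, CH2Cl2, rt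
Reagents that add atoms: none
Why: Allylic oxidation with MnO2 converts the primary allylic alcohol to the enal under neutral conditions that should not isomerise the trisubstituted alkene.

Step 5
Reactants: 7 (2E)-3-{[(tert-butyldiphenylsilyl)oxy]methyl}hepta-2,6-dienal; 8 tert-butyldimethyl(prop-2-yn-1-yloxy)silane
Product: 10 (4R,5E)-1-[(tert-butyldimethylsilyl)oxy]-6-{[(tert-butyldiphenylsilyl)oxy]methyl}deca-5,9-dien-2-yn-4-ol, via alkynylzinc 9 (not isolated)
Conditions: Me2Zn, (S,S)-ProPhenol (20 mol%), Ph3P=O (40 mol%), toluene, 0 °C; aq. NH4Cl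
Reagents that add atoms: none
Why: Catalytic asymmetric alkynylation of the enal by the zinc acetylide inside the chiral dinuclear zinc–ProPhenol pocket (reagent-controlled 1,2-addition) sets C6 as R, and any minor enantiomer becomes a separable diastereomer after step 9.

Step 6
Reactants: 10 (4R,5E)-propargylic alcohol
Product: 11 4-O-(4-methoxybenzyl) ether of 10
Conditions: NaH, PMBCl, Bu4NI (cat.), DMF, 0 °C to rt
Reagents that add atoms: 4-methoxybenzyl chloride, COc1ccc(CCl)cc1
Why: Williamson etherification under basic conditions protects O6 without ionising the doubly activated carbinol and gives a group that is later removed oxidatively beside silyl ethers and the epoxide.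

Step 7
Reactants: 11 4-O-(4-methoxybenzyl) ether of 10
Product: 12 (4R,5E)-6-{[(tert-butyldiphenylsilyl)oxy]methyl}-4-[(4-methoxybenzyl)oxy]deca-5,9-dien-2-yn-1-ol
Conditions: PPTS, MeOH, rt
Reagents that add atoms: none
Why: Acid-catalysed methanolysis (selective desilylation) cleaves the primary TBS ether far faster than the primary TBDPS ether and should leave the PMB ether intact.

Step 8
Reactants: 12 (4R,5E)-dienynol
Product: 13 (2Z,4S,5E)-6-{[(tert-butyldiphenylsilyl)oxy]methyl}-4-[(4-methoxybenzyl)oxy]deca-2,5,9-trien-1-ol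
Conditions: H2 (1 atm), Pd/CaCO3 poisoned with Pb(OAc)2 (Lindlar catalyst), quinoline, EtOAc, rt
Reagents that add atoms: none
Why: Lindlar semi-hydrogenation adds hydrogen syn to the alkyne to give the Z-allylic alcohol, and the poisoned catalyst should spare the terminal and trisubstituted alkenes when uptake is stopped at one equivalent (the C6 descriptor changes to S by priority only).

Step 9
Reactants: 13 (2Z,4S,5E)-trienol
Product: 14 {(2S,3R)-3-[(1R,2E)-3-{[(tert-butyldiphenylsilyl)oxy]methyl}-1-[(4-methoxybenzyl)oxy]hepta-2,6-dien-1-yl]oxiran-2-yl}methanol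
Conditions: Ti(OiPr)4 (0.3 equiv), L-(+)-DIPT (0.36 equiv), t-BuOOH, 4 Å molecular sieves, CH2Cl2, −20 °C
Reagents that add atoms: tert-butyl hydroperoxide, CC(C)(C)OO
Why: Sharpless asymmetric epoxidation directed by the C9 hydroxyl touches only the C7=C8 alkene, and L-(+)-tartrate delivers oxygen to the face that gives the (2S,3R)-cis-epoxy alcohol, which is also the face anti to the C6 ether oxygen in the A(1,3)-minimised conformer, so reagent and substrate control should reinforce each other.

Step 10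
Reactants: 14 (2S,3R)-epoxy alcohol
Product: 15 (2R,3R)-3-[(1R,2E)-3-{[(tert-butyldiphenylsilyl)oxy]methyl}-1-[(4-methoxybenzyl)oxy]hepta-2,6-dien-1-yl]oxirane-2-carbaldehyde
Conditions: Dess–Martin periodinane, NaHCO3, CH2Cl2, 0 °C; used crude
Reagents that add atoms: none
Why: Buffered Dess–Martin oxidation gives the cis-epoxy aldehyde without base strong enough to epimerise C8 or open the epoxide.

Step 11
Reactants: 16 2-bromoprop-2-en-1-ol
Product: 17 [(2-bromoprop-2-en-1-yl)oxy](tert-butyl)diphenylsilane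
Conditions: TBDPSCl, imidazole, CH2Cl2, rt
Reagents that add atoms: tert-butyl(chloro)diphenylsilane, CC(C)(C)[Si](Cl)(c1ccccc1)c1ccccc1
Why: Standard O-silylation gives the C10/C14 building block, and the bulky silyl group slows O-to-C silyl migration in the derived vinyllithium.

Step 12
Reactants: 15 (2R,3R)-cis-epoxy aldehyde; 17 [(2-bromoprop-2-en-1-yl)oxy](tert-butyl)diphenylsilane
Product: 20 acyclic (6R,7R,8R,9S)-diene with 6-O-PMB 7,8-epoxide 9-O-TES, via vinyllithium 18 (not isolated), via lithium alkoxide 19 (not isolated)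
Conditions: 17, t-BuLi (2 equiv), Et2O, −78 °C; add 15, −78 °C; then TESCl, THF, −78 to 0 °C
Reagents that add atoms: chlorotriethylsilane, CC[Si](Cl)(CC)CC
Why: Bromine–lithium exchange gives the 2-lithioallyl ether, which adds to the cis-epoxy aldehyde under Felkin–Anh control (epoxide C–O bond anti to the incoming nucleophile, no chelation) to set C9 as S, erythro to the epoxide, and silylating the lithium alkoxide in the same flask avoids handling the free epoxy alcohol.

Step 13
Reactants: 20 acyclic (6R,7R,8R,9S)-diene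
Product: 21 (6R,7R,8R,9S)-7,8-epoxy-6-[(4-methoxybenzyl)oxy]-9-(triethylsilyloxy)-14,15-bis(tert-butyldiphenylsilyloxy)germacra-1(10),4-diene
Conditions: second-generation Grubbs catalyst RuCl2(=CHPh)(H2IMes)(PCy3) (10 mol%), toluene (1 mM), 80 °C
Reagents that add atoms: none
Why: Ring-closing metathesis loads the catalyst on the unhindered C1 vinyl group and closes onto the 1,1-disubstituted C10 alkene with loss of ethene; the cis-epoxide and the ring-cis C4=C5 alkene bend the chain, and the ring-cis trisubstituted C1=C10 alkene is the less strained isomer in a ten-membered ring.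

Step 14
Reactants: 21 ten-membered 6-O-PMB epoxide
Product: 22 (6R,7R,8R,9S)-7,8-epoxy-9-(triethylsilyloxy)-14,15-bis(tert-butyldiphenylsilyloxy)germacra-1(10),4-dien-6-ol
Conditions: DDQ, CH2Cl2/pH 7 buffer, 0 °C
Reagents that add atoms: none
Why: Oxidative PMB cleavage under buffered conditions frees O6 alone and should leave the silyl ethers, the epoxide and both alkenes untouched.

Step 15
Reactants: 22 ten-membered 6-ol; 23 (diethoxyphosphoryl)acetic acid
Product: 24 6-O-[(diethoxyphosphoryl)acetyl] derivative of 22 (key-step precursor)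
Conditions: DCC, DMAP (cat.), CH2Cl2, 0 °C to rt
Reagents that add atoms: none
Why: Steglich esterification of the secondary allylic alcohol with the phosphonoacetic acid is a mild, neutral acylation compatible with the adjacent epoxide.

Step 16
Reactants: 24 ten-membered 7,8-cis-epoxide O6 diethylphosphonoacetate
Product: 27 α-phosphono trans-lactone with free C8 hydroxyl (6R,7R,8R,9S; C11 epimers), via sodium enolate 25 (not isolated), via cyclised sodium enolate 26 (not isolated)
Conditions: NaH (1.0 equiv), THF, 0 °C; LiClO4 (2 equiv), 50 °C; then AcOH, 0 °C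
Reagents that add atoms: none
Why: NaH removes a proton from the phosphonoacetate CH2, the only acidic site, and the carbon of enolate 25 attacks C7 from the face opposite the epoxide oxygen in an intramolecular SN2 opening, so the C7–C11 bond, the γ-lactone and the C8 alkoxide form in one event; the alkoxide is then protonated by the much more acidic C11–H to give stabilised enolate 26, which is quenched with AcOH. The closest known reaction types are the epoxynitrile-type cyclisation of tethered stabilised carbanions onto epoxides and the trans-lactone annulation of epoxides with phosphonoacetate or malonate anions. The lactone closes in the 5-exo-tet mode, the breaking C7–O bond lying outside the new ring, from a conformer with H6 and H7 anti and O6 anticlinal to the epoxide oxygen about C6–C7. C7 is set by stereospecific inversion, which turns the epoxide syn to O6 into the trans-fused lactone with C11 anti to O8, while C11 forms as a mixture that is erased in step 18. The step needs attack at C7 rather than C8, which the tether length secures (5-exo against 6-endo, with C8 further shielded by the C9 silyl ether), and C- rather than O-alkylation, which the soft phosphonate-stabilised carbanion and LiClO4 activation of the epoxide favour. It also needs the lactone to stay on O6, which one equivalent of base secures because no free C8 alkoxide then survives to translactonise.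

Step 17
Reactants: 27 α-phosphono trans-lactone; 28 (2S)-2-methylbutanoic acid
Product: 29 8-O-[(2S)-2-methylbutanoyl] α-phosphono lactone (6R,7S,8R,9S; C11 epimers)
Conditions: DCC, DMAP, CH2Cl2, rt
Reagents that add atoms: none
Why: Steglich esterification acylates the only free hydroxyl without deprotonating the phosphonolactone C–H, and doing it before the olefination removes the hydroxyl that could translactonise to the 8,12-olide.

Step 18
Reactants: 29 8-O-acyl α-phosphono lactone
Product: 30 (6R,7S,8R,9S)-8-[(2S)-2-methylbutanoyloxy]-9-(triethylsilyloxy)-14,15-bis(tert-butyldiphenylsilyloxy)germacra-1(10),4,11(13)-trien-12,6-olide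
Conditions: K2CO3, 37% aq. CH2O, THF, rt
Reagents that add atoms: formaldehyde, C=O
Why: Horner–Wadsworth–Emmons olefination of the α-phosphono lactone with formaldehyde installs the C11=C13 methylene under mild carbonate conditions that should not cleave the esters.

Step 19
Reactants: 30 α-methylene lactone 9-O-TES ether
Product: 31 9-hydroxy α-methylene lactone (14,15-bis-TBDPS ether)
Conditions: HF·pyridine, pyridine, THF, 0 °C
Reagents that add atoms: none
Why: Buffered fluoride desilylation removes the secondary TES ether much faster than the two primary TBDPS ethers, and the acidic medium disfavours acyl migration from O8.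

Step 20
Reactants: 31 9-hydroxy α-methylene lactone
Product: 32 9-O-acetyl α-methylene lactone (14,15-bis-TBDPS ether)
Conditions: Ac2O, pyridine, DMAP (cat.), CH2Cl2, 0 °C to rt
Reagents that add atoms: acetic anhydride, CC(=O)OC(C)=O
Why: Standard acetylation of the only free hydroxyl places the acetate on O9 while both primary alcohols are still silylated.

Step 21
Reactants: 32 9-O-acetyl bis-TBDPS ether
Product: 33 target, (6R,7S,8R,9S)-9-acetoxy-14,15-dihydroxy-8-[(2S)-2-methylbutanoyloxy]germacra-1(10),4,11(13)-trien-12,6-olide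
Conditions: HF·pyridine, THF, 0 °C to rt
Reagents that add atoms: none
Why: Acidic fluoride desilylation frees both primary allylic alcohols without the basic conditions that would move the O9 acetate to O14 or add to the α-methylene lactone.

**Compound list**
1 | but-2-yne-1,4-diol | OCC#CCO | starting material
2 | 4-[(tert-butyldiphenylsilyl)oxy]but-2-yn-1-ol | OCC#CCO[Si](c1ccccc1)(c1ccccc1)C(C)(C)C | intermediate
3 | sodium cyclic vinylalanate (five-membered O–Al–C=C–CH2 ring, Al bearing two 2-methoxyethoxy groups, ring carbon bonded to Al carrying CH2OTBDPS) | [Na+].COCCO[Al-]1(OCCOC)OCC=C1CO[Si](c2ccccc2)(c2ccccc2)C(C)(C)C | intermediate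
4 | (2Z)-4-[(tert-butyldiphenylsilyl)oxy]-3-iodobut-2-en-1-ol | OC/C=C(\I)CO[Si](c1ccccc1)(c1ccccc1)C(C)(C)C | intermediate
5 | but-3-en-1-ylzinc bromide | C=CCC[Zn]Br | starting material
6 | (2E)-3-{[(tert-butyldiphenylsilyl)oxy]methyl}hepta-2,6-dien-1-ol (butenyl chain cis to CH2OH) | OC/C=C(\CCC=C)CO[Si](c1ccccc1)(c1ccccc1)C(C)(C)C | intermediate
7 | (2E)-3-{[(tert-butyldiphenylsilyl)oxy]methyl}hepta-2,6-dienal (butenyl chain cis to CHO) | O=C/C=C(\CCC=C)CO[Si](c1ccccc1)(c1ccccc1)C(C)(C)C | intermediate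
8 | tert-butyldimethyl(prop-2-yn-1-yloxy)silane | C#CCO[Si](C)(C)C(C)(C)C | starting material
9 | methyl[3-(tert-butyldimethylsilyloxy)prop-1-yn-1-yl]zinc | C[Zn]C#CCO[Si](C)(C)C(C)(C)C | intermediate
10 | (4R,5E)-1-[(tert-butyldimethylsilyl)oxy]-6-{[(tert-butyldiphenylsilyl)oxy]methyl}deca-5,9-dien-2-yn-4-ol | O[C@@H](C#CCO[Si](C)(C)C(C)(C)C)/C=C(\CCC=C)CO[Si](c1ccccc1)(c1ccccc1)C(C)(C)C | intermediate
11 | 4-O-(4-methoxybenzyl) ether of 10 (4R,5E) | COc1ccc(CO[C@@H](C#CCO[Si](C)(C)C(C)(C)C)/C=C(\CCC=C)CO[Si](c2ccccc2)(c2ccccc2)C(C)(C)C)cc1 | intermediate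
12 | (4R,5E)-6-{[(tert-butyldiphenylsilyl)oxy]methyl}-4-[(4-methoxybenzyl)oxy]deca-5,9-dien-2-yn-1-ol | COc1ccc(CO[C@@H](C#CCO)/C=C(\CCC=C)CO[Si](c2ccccc2)(c2ccccc2)C(C)(C)C)cc1 | intermediate
13 | (2Z,4S,5E)-6-{[(tert-butyldiphenylsilyl)oxy]methyl}-4-[(4-methoxybenzyl)oxy]deca-2,5,9-trien-1-ol | COc1ccc(CO[C@@H](/C=C\CO)/C=C(\CCC=C)CO[Si](c2ccccc2)(c2ccccc2)C(C)(C)C)cc1 | intermediate
14 | {(2S,3R)-3-[(1R,2E)-3-{[(tert-butyldiphenylsilyl)oxy]methyl}-1-[(4-methoxybenzyl)oxy]hepta-2,6-dien-1-yl]oxiran-2-yl}methanol | COc1ccc(CO[C@@H]([C@H]2O[C@H]2CO)/C=C(\CCC=C)CO[Si](c3ccccc3)(c3ccccc3)C(C)(C)C)cc1 | intermediate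
15 | (2R,3R)-3-[(1R,2E)-3-{[(tert-butyldiphenylsilyl)oxy]methyl}-1-[(4-methoxybenzyl)oxy]hepta-2,6-dien-1-yl]oxirane-2-carbaldehyde | COc1ccc(CO[C@@H]([C@H]2O[C@H]2C=O)/C=C(\CCC=C)CO[Si](c3ccccc3)(c3ccccc3)C(C)(C)C)cc1 | intermediate
16 | 2-bromoprop-2-en-1-ol | OCC(Br)=C | starting material
17 | [(2-bromoprop-2-en-1-yl)oxy](tert-butyl)diphenylsilane | C=C(Br)CO[Si](c1ccccc1)(c1ccccc1)C(C)(C)C | intermediate
18 | [3-(tert-butyldiphenylsilyloxy)prop-1-en-2-yl]lithium | [Li]C(=C)CO[Si](c1ccccc1)(c1ccccc1)C(C)(C)C | intermediate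
19 | lithium C9 alkoxide of the Felkin adduct (6R,7R,8S,9S) | COc1ccc(CO[C@@H]([C@H]2O[C@H]2[C@@H](O[Li])C(=C)CO[Si](c3ccccc3)(c3ccccc3)C(C)(C)C)/C=C(\CCC=C)CO[Si](c3ccccc3)(c3ccccc3)C(C)(C)C)cc1 | intermediate
20 | acyclic (6R,7R,8R,9S)-diene: C1=CH2 terminus, ring-cis C4=C5 alkene bearing CH2OTBDPS (C15), 6-O-PMB, 7,8-cis-epoxide, 9-O-TES, C10(=CH2)CH2OTBDPS | COc1ccc(CO[C@@H]([C@H]2O[C@H]2[C@@H](O[Si](CC)(CC)CC)C(=C)CO[Si](c3ccccc3)(c3ccccc3)C(C)(C)C)/C=C(\CCC=C)CO[Si](c3ccccc3)(c3ccccc3)C(C)(C)C)cc1 | intermediate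
21 | (1(10)Z,4E,6R,7R,8R,9S)-7,8-epoxy-6-[(4-methoxybenzyl)oxy]-9-(triethylsilyloxy)-14,15-bis(tert-butyldiphenylsilyloxy)germacra-1(10),4-diene (both ring alkenes ring-cis) | COc1ccc(CO[C@@H]2/C=C(/CO[Si](c3ccccc3)(c3ccccc3)C(C)(C)C)CC/C=C(/CO[Si](c3ccccc3)(c3ccccc3)C(C)(C)C)[C@H](O[Si](CC)(CC)CC)[C@@H]3O[C@H]23)cc1 | intermediate
22 | (6R,7R,8R,9S)-7,8-epoxy-9-(triethylsilyloxy)-14,15-bis(tert-butyldiphenylsilyloxy)germacra-1(10),4-dien-6-ol | O[C@@H]1/C=C(/CO[Si](c2ccccc2)(c2ccccc2)C(C)(C)C)CC/C=C(/CO[Si](c2ccccc2)(c2ccccc2)C(C)(C)C)[C@H](O[Si](CC)(CC)CC)[C@@H]2O[C@H]12 | intermediate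
23 | (diethoxyphosphoryl)acetic acid | OC(=O)CP(=O)(OCC)OCC | starting material
24 | 6-O-[(diethoxyphosphoryl)acetyl] ester of 22 (6R,7R,8R,9S), key-step precursor | CCOP(=O)(OCC)CC(=O)O[C@@H]1/C=C(/CO[Si](c2ccccc2)(c2ccccc2)C(C)(C)C)CC/C=C(/CO[Si](c2ccccc2)(c2ccccc2)C(C)(C)C)[C@H](O[Si](CC)(CC)CC)[C@@H]2O[C@H]12 | intermediate
25 | sodium enolate of 24 | [Na+].CCOP(=O)(OCC)C=C([O-])O[C@@H]1/C=C(/CO[Si](c2ccccc2)(c2ccccc2)C(C)(C)C)CC/C=C(/CO[Si](c2ccccc2)(c2ccccc2)C(C)(C)C)[C@H](O[Si](CC)(CC)CC)[C@@H]2O[C@H]12 | intermediate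
26 | sodium enolate of lactone 27 (C11 anion, free C8 hydroxyl) | [Na+].CCOP(=O)(OCC)C1=C([O-])O[C@@H]2/C=C(/CO[Si](c3ccccc3)(c3ccccc3)C(C)(C)C)CC/C=C(/CO[Si](c3ccccc3)(c3ccccc3)C(C)(C)C)[C@H](O[Si](CC)(CC)CC)[C@H](O)[C@@H]12 | intermediate
27 | (6R,7R,8R,9S)-11-(diethoxyphosphoryl)-8-hydroxy-9-(triethylsilyloxy)-14,15-bis(tert-butyldiphenylsilyloxy)-13-norgermacra-1(10),4-dien-12,6-olide, trans-fused, C11 epimers (key-step product) | CCOP(=O)(OCC)C1C(=O)O[C@@H]2/C=C(/CO[Si](c3ccccc3)(c3ccccc3)C(C)(C)C)CC/C=C(/CO[Si](c3ccccc3)(c3ccccc3)C(C)(C)C)[C@H](O[Si](CC)(CC)CC)[C@H](O)[C@@H]12 | intermediate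
28 | (2S)-2-methylbutanoic acid | CC[C@H](C)C(O)=O | starting material
29 | 8-O-[(2S)-2-methylbutanoyl] ester of 27 (6R,7S,8R,9S; C11 epimers) | CCOP(=O)(OCC)C1C(=O)O[C@@H]2/C=C(/CO[Si](c3ccccc3)(c3ccccc3)C(C)(C)C)CC/C=C(/CO[Si](c3ccccc3)(c3ccccc3)C(C)(C)C)[C@H](O[Si](CC)(CC)CC)[C@H](OC(=O)[C@@H](C)CC)[C@@H]12 | intermediate
30 | (6R,7S,8R,9S)-8-[(2S)-2-methylbutanoyloxy]-9-(triethylsilyloxy)-14,15-bis(tert-butyldiphenylsilyloxy)germacra-1(10),4,11(13)-trien-12,6-olide | C=C1C(=O)O[C@@H]2/C=C(/CO[Si](c3ccccc3)(c3ccccc3)C(C)(C)C)CC/C=C(/CO[Si](c3ccccc3)(c3ccccc3)C(C)(C)C)[C@H](O[Si](CC)(CC)CC)[C@H](OC(=O)[C@@H](C)CC)[C@@H]12 | intermediate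
31 | 9-hydroxy analogue of 30 (TES removed) | C=C1C(=O)O[C@@H]2/C=C(/CO[Si](c3ccccc3)(c3ccccc3)C(C)(C)C)CC/C=C(/CO[Si](c3ccccc3)(c3ccccc3)C(C)(C)C)[C@H](O)[C@H](OC(=O)[C@@H](C)CC)[C@@H]12 | intermediate
32 | 9-O-acetyl derivative of 31 | C=C1C(=O)O[C@@H]2/C=C(/CO[Si](c3ccccc3)(c3ccccc3)C(C)(C)C)CC/C=C(/CO[Si](c3ccccc3)(c3ccccc3)C(C)(C)C)[C@H](OC(C)=O)[C@H](OC(=O)[C@@H](C)CC)[C@@H]12 | intermediate
33 | (1(10)Z,4E,6R,7S,8R,9S)-9-acetoxy-14,15-dihydroxy-8-[(2S)-2-methylbutanoyloxy]germacra-1(10),4,11(13)-trien-12,6-olide | C=C1C(=O)O[C@@H]2/C=C(/CO)CC/C=C(/CO)[C@H](OC(C)=O)[C@H](OC(=O)[C@@H](C)CC)[C@@H]12 | target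

**Step count**
Total: 21 steps. Longest linear sequence: 20 steps (steps 1–10 and 12–21).

**Steps most likely to fail**

Step 16 (lactone annulation in the ring). The enolate carbon may not reach the back of C7 in the accessible ring conformers, since the ester must turn s-trans and O6 must stand anticlinal to the epoxide oxygen. The result would be no reaction, opening at C8, or migration of the lactone to O8. The fallback sets out from 20 and comes back at 27: it performs the same annulation on the conformationally free acyclic chain and closes the carbocycle afterwards. DDQ in buffered CH2Cl2 removes the PMB group from 20 to give the acyclic C6 alcohol F1. DCC/DMAP esterification with 23 gives the acyclic O6 diethylphosphonoacetate F2. NaH (1.0 equiv) with LiClO4 in THF then gives the acyclic α-phosphono trans-γ-lactone with free C8 hydroxyl F3. Ring-closing metathesis of F3 with the second-generation Grubbs catalyst RuCl2(=CHPh)(H2IMes)(PCy3) in dilute toluene returns 27.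

Step 13 (ring-closing metathesis). The alkylidene formed at C1 may fail to engage the hindered 1,1-disubstituted C10 alkene and be diverted into dimerisation, or the ring may close to the ring-trans alkene. The fallback sets out from 4 and 15 and comes back at 21: it moves catalyst loading to C10 with a relay tether. O-Allylation of 4 (NaH, allyl bromide, THF) gives the allyl ether tert-butyl({(2Z)-2-iodo-4-[(prop-2-en-1-yl)oxy]but-2-en-1-yl}oxy)diphenylsilane F4. Iodine–lithium exchange (t-BuLi, Et2O, −78 °C), addition to 15 and silylation with TESCl give the relay triene F5, the analogue of 20 whose C10 methylene carbon carries CH2OCH2CH=CH2. With the same ruthenium catalyst, the terminal allyl ether is expected to load first and expel 2,5-dihydrofuran, leaving the alkylidene on C10, which closes onto the C1 vinyl group to give 21.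

Step 12 (alkenyl addition). Facial selectivity at C9 may be poor if the Felkin–Anh preference of the cis-epoxy aldehyde is eroded. The fallback sets out from 15 (with 18 from 17) and comes back at 20: it resets C9 by chelation-controlled reduction. The addition is quenched with aq. NH4Cl instead of TESCl to give the C9-epimeric alcohols F6. Dess–Martin oxidation gives the α,β-epoxy enone F7. Zn(BH4)2 in Et2O at −30 °C, delivering hydride to the zinc chelate of ketone and epoxide oxygens, should give the erythro (9S)-alcohol F8. TESCl and imidazole in CH2Cl2 then return 20.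

**Further compounds**
F1 | step 16 | acyclic (6R,7R,8R,9S) C6 alcohol (20 without PMB) | O[C@@H]([C@H]1O[C@H]1[C@@H](O[Si](CC)(CC)CC)C(=C)CO[Si](c2ccccc2)(c2ccccc2)C(C)(C)C)/C=C(\CCC=C)CO[Si](c2ccccc2)(c2ccccc2)C(C)(C)C
F2 | step 16 | acyclic O6 diethylphosphonoacetate of F1 | CCOP(=O)(OCC)CC(=O)O[C@@H]([C@H]1O[C@H]1[C@@H](O[Si](CC)(CC)CC)C(=C)CO[Si](c2ccccc2)(c2ccccc2)C(C)(C)C)/C=C(\CCC=C)CO[Si](c2ccccc2)(c2ccccc2)C(C)(C)C
F3 | step 16 | acyclic α-phosphono trans-γ-lactone with free C8 hydroxyl (C11 epimers) | CCOP(=O)(OCC)C1C(=O)O[C@H](/C=C(\CCC=C)CO[Si](c2ccccc2)(c2ccccc2)C(C)(C)C)[C@H]1[C@@H](O)[C@@H](O[Si](CC)(CC)CC)C(=C)CO[Si](c2ccccc2)(c2ccccc2)C(C)(C)C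
F4 | step 13 | tert-butyl({(2Z)-2-iodo-4-[(prop-2-en-1-yl)oxy]but-2-en-1-yl}oxy)diphenylsilane | C=CCOC/C=C(\I)CO[Si](c1ccccc1)(c1ccccc1)C(C)(C)C
F5 | step 13 | relay triene (20 with CH2OCH2CH=CH2 on the C10 methylene carbon) | COc1ccc(CO[C@@H]([C@H]2O[C@H]2[C@@H](O[Si](CC)(CC)CC)/C(=C\COCC=C)CO[Si](c3ccccc3)(c3ccccc3)C(C)(C)C)/C=C(\CCC=C)CO[Si](c3ccccc3)(c3ccccc3)C(C)(C)C)cc1
F6 | step 12 | C9-epimeric alcohols from addition of 18 to 15 | COc1ccc(CO[C@@H]([C@H]2O[C@H]2C(O)C(=C)CO[Si](c3ccccc3)(c3ccccc3)C(C)(C)C)/C=C(\CCC=C)CO[Si](c3ccccc3)(c3ccccc3)C(C)(C)C)cc1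
F7 | step 12 | C9 ketone (α,β-epoxy enone) | COc1ccc(CO[C@@H]([C@H]2O[C@H]2C(=O)C(=C)CO[Si](c3ccccc3)(c3ccccc3)C(C)(C)C)/C=C(\CCC=C)CO[Si](c3ccccc3)(c3ccccc3)C(C)(C)C)cc1
F8 | step 12 | (9S)-alcohol (20 without TES) | COc1ccc(CO[C@@H]([C@H]2O[C@H]2[C@@H](O)C(=C)CO[Si](c3ccccc3)(c3ccccc3)C(C)(C)C)/C=C(\CCC=C)CO[Si](c3ccccc3)(c3ccccc3)C(C)(C)C)cc1
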